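**Plan**

- Retrosynthesis, late cuts: the six silyl ethers come off last. The central C18=C19–C20=C21 diene of the all-E C16–C25 pentaene is then folded back into the C18–C21 σ-bond of a trans-3,4-dialkenylcyclobutene, which contracts the 28-membered lactone (C1–C27 plus O) to a 26-membered one. This works because that diene is flanked by the C16=C17 alkene and the C22–C25 diene, which become the two alkenyl arms.
- Further cuts: C16=C17 (ring-closing Julia–Kocienski), C22=C23 (intermolecular Julia–Kocienski, both from one bis-sulfone made from cis-cyclobut-3-ene-1,2-dicarboxylic anhydride), the ester C1–O27, and in the C1–C16 acid C2–C3 and C14–C15 (Evans aldols), C9–C10 (methyl ketone aldol), C12–C13 (Weinreb acylation) and C6–C7 (epoxide opening).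
- Forward order: C10–C16 ketone plus C3–C9 aldehyde give the C3–C16 polyol, then the C1–C16 acid; esterification with the C23–C28 hydroxy-enal; olefination at C23 with the bis-sulfone; oxidation at C16; ring closure at C16=C17 at −78 °C to the 26-membered cyclobutene lactone; thermal ring expansion to the 28-membered lactone; desilylation.
- Stereochemistry: C14/C15 and C2/C3 from Evans syn aldols; C13 from 1,3-anti reduction; C9 from a 1,5-anti boron aldol; C11 from 1,3-syn reduction; C5 from (R)-2-[2-(benzyloxy)ethyl]oxirane; C26/C27 from (2R,3R)-butane-2,3-diol. Alkene geometry comes from Julia–Kocienski olefination (E), cross-metathesis (E) and outward conrotation (E,E).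
- Design point: a trans-3,4-dialkenylcyclobutene is expected to open near ambient temperature. The second alkenyl arm is therefore created only in the ring-closing event, when the lactone is already in place.

Key step: step 32

Remark: carbons are numbered as in the macrolide (C1 lactone carbonyl through C27, the O-bearing carbon; C28 is its methyl).
Remark: the cyclobutene linchpin is used as the racemate, so the three compounds that hold both it and the chiral chain should form as roughly equimolar pairs of diastereomers that differ only at C18/C21 (one is drawn); both converge in the key step.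
Remark: triethylsilyl ethers are chosen for the late stages so that the last step needs only buffered fluoride at 0 °C.

**Route**

Step 1
Reactants: 1 (S)-4-benzyl-3-propanoyl-1,3-oxazolidin-2-one; 2 2-[(tert-butyldimethylsilyl)oxy]acetaldehyde
Product: 3 syn aldol imide (C13–C16)
Conditions: Bu2BOTf, iPr2NEt, CH2Cl2, −78 to 0 °C; H2O2, MeOH, pH 7 buffer
Reagents that add atoms: none
Why: Evans syn aldol in which the Z-boron enolate of the (S)-benzyl oxazolidinone adds through a Zimmerman–Traxler chair on the face fixed by the auxiliary, setting C14 and C15 (2S,3S in the adduct).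

Step 2
Reactants: 3 syn aldol imide
Product: 4 Weinreb amide (C13–C16)
Conditions: MeNH(OMe)·HCl, AlMe3, THF, −20 to 0 °C
Reagents that add atoms: N,O-dimethylhydroxylamine hydrochloride, CNOC.Cl
Why: AlMe3-mediated transamidation of a β-hydroxy imide to the Weinreb amide, assisted by the free hydroxyl, releases the auxiliary without touching C14 or C15.

Step 3
Reactants: 4 Weinreb amide; 5 (2-methylprop-2-en-1-yl)magnesium chloride
Product: 6 β-hydroxy ketone (C10–C16, C13 ketone)
Conditions: THF, −78 to −20 °C; NH4Cl (aq), cold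
Reagents that add atoms: none
Why: Grignard addition to a Weinreb amide stops at the ketone through the chelated tetrahedral intermediate, and the methallyl group brings C10–C12 as a masked acetonyl unit while the cold neutral work-up protects the C14 stereocentre.

Step 4
Reactants: 6 β-hydroxy ketone
Product: 7 1,3-anti diol (C13, C15)
Conditions: Me4NBH(OAc)3, MeCN/AcOH, −30 °C
Reagents that add atoms: none
Why: Evans–Saksena reduction delivers hydride intramolecularly from the C15 alkoxyborohydride through a chair transition state and so sets C13 anti to C15.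

Step 5
Reactants: 7 1,3-anti diol
Product: 8 acetonide
Conditions: Me2C(OMe)2, PPTS (cat.), CH2Cl2, rt
Reagents that add atoms: 2,2-dimethoxypropane, COC(C)(C)OC
Why: Acid-catalysed transketalisation ties the diol into an acetonide, which adds no stereocentre and leaves an ether-type β-oxygen at C13 for the later 1,5-induction.

Step 6
Reactants: 8 acetonide
Product: 9 C10–C16 methyl ketone
Conditions: OsO4 (cat.), NaIO4, 2,6-lutidine, dioxane/H2O, rt
Reagents that add atoms: osmium tetroxide, O=[Os](=O)(=O)=O; sodium periodate, [Na+].[O-]I(=O)(=O)=O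
Why: Lemieux–Johnson cleavage of the 1,1-disubstituted alkene gives the methyl ketone under buffered conditions that the acetonide and the silyl ether tolerate.

Step 7
Reactants: 10 (R)-2-[2-(benzyloxy)ethyl]oxirane; 11 but-3-en-1-ylmagnesium bromide
Product: 12 (S)-1-(benzyloxy)oct-7-en-3-ol
Conditions: CuI (10 mol%), THF, −40 to 0 °C
Reagents that add atoms: none
Why: CuI-catalysed Grignard opening of the terminal epoxide at its CH2 carbon forms C6–C7 and carries the epoxide stereocentre over unchanged as C5.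

Step 8
Reactants: 12 (S)-1-(benzyloxy)oct-7-en-3-ol
Product: 13 triethylsilyl ether of 12
Conditions: Et3SiCl, imidazole, CH2Cl2, 0 °C
Reagents that add atoms: chlorotriethylsilane, CC[Si](Cl)(CC)CC
Why: Imidazole-promoted silylation protects C5-OH with a group that step 12 removes cleanly.

Step 9
Reactants: 13 triethylsilyl ether
Product: 14 C3–C9 aldehyde
Conditions: OsO4 (cat.), NaIO4, 2,6-lutidine, dioxane/H2O, rt
Reagents that add atoms: osmium tetroxide, O=[Os](=O)(=O)=O; sodium periodate, [Na+].[O-]I(=O)(=O)=O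
Why: Lemieux–Johnson cleavage of the terminal alkene gives the C9 aldehyde without affecting the benzyl or silyl ether.

Step 10
Reactants: 9 C10–C16 methyl ketone; 14 C3–C9 aldehyde
Product: 15 C3–C16 β-hydroxy ketone
Conditions: (c-C6H11)2BCl, Et3N, Et2O, −78 to −20 °C; H2O2, MeOH, pH 7 buffer
Reagents that add atoms: none
Why: Boron-mediated methyl ketone aldol in which (c-C6H11)2BCl/Et3N enolises the methyl side and the β-alkoxy oxygen at C13 should direct addition 1,5-anti, setting C9 (S).

Step 11
Reactants: 15 C3–C16 β-hydroxy ketone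
Product: 16 C9/C11 syn diol
Conditions: Et2BOMe, NaBH4, THF/MeOH, −78 °C; AcOH, then evaporation from MeOH
Reagents that add atoms: none
Why: Narasaka–Prasad reduction of the diethylboron chelate by external axial hydride gives the 1,3-syn diol and sets C11.

Step 12
Reactants: 16 C9/C11 syn diol
Product: 17 C3–C16 hexaol (C3 benzyl ether)
Conditions: camphor-10-sulfonic acid, MeOH, rt
Reagents that add atoms: none
Why: Acid-catalysed methanolysis removes the acetonide, the primary TBS ether and the C5 triethylsilyl ether in one operation so that a uniform set of silyl ethers can follow, while the benzyl ether is inert.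

Step 13
Reactants: 17 hexaol
Product: 18 hexakis(triethylsilyl) ether
Conditions: Et3SiOTf, 2,6-lutidine, CH2Cl2, −78 to 0 °C
Reagents that add atoms: triethylsilyl trifluoromethanesulfonate, CC[Si](CC)(CC)OS(=O)(=O)C(F)(F)F
Why: Exhaustive silylation with the silyl triflate reaches the hindered secondary hydroxyls at C13 and C15 as well as the primary C16 hydroxyl.

Step 14
Reactants: 18 hexakis(triethylsilyl) ether
Product: 19 C3 primary alcohol
Conditions: H2 (1 atm), Pd(OH)2/C, EtOAc, rt
Reagents that add atoms: none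
Why: Hydrogenolysis of the benzyl ether in a non-protic solvent frees C3-OH while the triethylsilyl ethers should persist.

Step 15
Reactants: 19 C3 primary alcohol
Product: 20 C3 aldehyde
Conditions: Dess–Martin periodinane, NaHCO3, CH2Cl2, 0 °C to rt
Reagents that add atoms: none
Why: Buffered Dess–Martin oxidation gives the β-silyloxy aldehyde without elimination.

Step 16
Reactants: 1 (S)-4-benzyl-3-propanoyl-1,3-oxazolidin-2-one; 20 C3 aldehyde
Product: 21 C1–C16 syn aldol imide
Conditions: Bu2BOTf, iPr2NEt, CH2Cl2, −78 to 0 °C; H2O2, MeOH, pH 7 buffer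
Reagents that add atoms: none
Why: A second Evans syn aldol under auxiliary control (Zimmerman–Traxler chair of the Z-boron enolate) sets C2 (S) and C3 (R) irrespective of the remote C5 stereocentre.

Step 17
Reactants: 21 C1–C16 syn aldol imide
Product: 22 heptakis(triethylsilyl) imide
Conditions: Et3SiOTf, 2,6-lutidine, CH2Cl2, −78 to 0 °C
Reagents that add atoms: triethylsilyl trifluoromethanesulfonate, CC[Si](CC)(CC)OS(=O)(=O)C(F)(F)F
Why: Silylation of the hindered β-hydroxy imide with the silyl triflate protects C3-OH before the auxiliary is removed.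

Step 18
Reactants: 22 heptakis(triethylsilyl) imide
Product: 23 C1–C16 acid
Conditions: LiOH, H2O2, THF/H2O, 0 °C; Na2SO3; citric acid to pH 4
Reagents that add atoms: hydrogen peroxide, OO; lithium hydroxide, [Li+].[OH-]
Why: Hydrolysis of the N-acyl oxazolidinone with lithium hydroperoxide attacks the exocyclic carbonyl selectively and should leave C2 unepimerised and the silyl ethers in place.

Step 19
Reactants: 24 (2R,3R)-butane-2,3-diol
Product: 25 (2R,3S)-3-bromobutan-2-yl acetate
Conditions: HBr (33% in AcOH), 0 °C to rt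
Reagents that add atoms: hydrogen bromide, Br; acetic acid, CC(=O)O
Why: HBr in acetic acid converts the diol through a cyclic acetoxonium ion (neighbouring-group participation) that bromide opens with inversion at one carbon, and the C2 symmetry of the diol makes both carbons equivalent.

Step 20
Reactants: 25 bromo acetate
Product: 26 (2R,3R)-2,3-dimethyloxirane
Conditions: KOH, HOCH2CH2OH, 60 to 100 °C, product distilled out
Reagents that add atoms: none
Why: Saponification followed by intramolecular Williamson displacement inverts the bromide carbon a second time and so returns the (R,R) configuration in the trans-epoxide.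

Step 21
Reactants: 26 (2R,3R)-2,3-dimethyloxirane; 27 vinylmagnesium bromide
Product: 28 (2R,3R)-3-methylpent-4-en-2-ol
Conditions: CuI (10 mol%), Et2O/THF, −30 to 0 °C
Reagents that add atoms: none
Why: CuI-catalysed Grignard opening of the C2-symmetric epoxide by SN2 attack with inversion sets C26 (R) and leaves the carbinol carbon C27 (R) untouched.

Step 22
Reactants: 28 (2R,3R)-3-methylpent-4-en-2-ol; 29 (E)-but-2-enal
Product: 30 C23–C28 hydroxy-enal
Conditions: second-generation Hoveyda–Grubbs catalyst RuCl2(H2IMes)(=CH-C6H4-2-OiPr) (5 mol%), CH2Cl2, 40 °C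
Reagents that add atoms: none
Why: Olefin cross-metathesis with excess crotonaldehyde, driven by loss of propene, should give the conjugated E-enal without touching C26.

Step 23
Reactants: 31 cis-cyclobut-3-ene-1,2-dicarboxylic anhydride
Product: 32 dimethyl cis-cyclobut-3-ene-1,2-dicarboxylate
Conditions: MeOH, H2SO4 (cat.), 50 °C
Reagents that add atoms: methanol, CO
Why: Methanolysis of the anhydride followed by Fischer esterification gives the meso diester well below the temperature at which this cyclobutene opens.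

Step 24
Reactants: 32 cis diester
Product: 33 dimethyl trans-cyclobut-3-ene-1,2-dicarboxylate (racemic)
Conditions: NaOMe (0.2 equiv), MeOH, 0 °C to rt
Reagents that add atoms: none
Why: Methoxide-mediated epimerisation through the ester enolate equilibrates the cis diester to the more stable trans diester, and catalytic base at or below ambient temperature limits migration of the ring double bond into conjugation.

Step 25
Reactants: 33 trans diester
Product: 34 trans-cyclobut-3-ene-1,2-diyldimethanol (racemic)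
Conditions: LiAlH4, Et2O, 0 °C
Reagents that add atoms: none
Why: LiAlH4 reduces both esters to primary alcohols and leaves the isolated cyclobutene alkene untouched.

Step 26
Reactants: 34 trans diol
Product: 35 trans bis-sulfide
Conditions: 1-phenyl-1H-tetrazole-5-thiol, PPh3, DIAD, THF, 0 °C to rt
Reagents that add atoms: 1-phenyl-1H-tetrazole-5-thiol, Sc1nnnn1-c1ccccc1
Why: Twofold Mitsunobu thioetherification with the acidic thiol proceeds at both primary carbons, and the trans ring fusion that a cyclic ether would need disfavours intramolecular etherification.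

Step 27
Reactants: 35 trans bis-sulfide
Product: 36 trans bis-sulfone linchpin
Conditions: (NH4)6Mo7O24·4H2O (cat.), H2O2 (30% aq), EtOH, 0 °C to rt
Reagents that add atoms: hydrogen peroxide, OO
Why: Molybdate-catalysed oxidation with H2O2 takes both sulfides to sulfones chemoselectively in the presence of the unactivated ring alkene.

Step 28
Reactants: 23 C1–C16 acid; 30 C23–C28 hydroxy-enal
Product: 37 ester-enal
Conditions: 2-methyl-6-nitrobenzoic anhydride (MNBA), DMAP, Et3N, CH2Cl2, rt
Reagents that add atoms: none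
Why: Shiina esterification (mixed anhydride with MNBA, acyl transfer by DMAP) joins the hindered C27 hydroxyl to C1 under nearly neutral conditions that should spare C2 and the enal.

Step 29
Reactants: 37 ester-enal; 36 trans bis-sulfone linchpin (threefold excess)
Product: 38 dienylcyclobutene sulfone
Conditions: KN(SiMe3)2 (added last), THF, −78 to −20 °C
Reagents that add atoms: none
Why: Julia–Kocienski olefination in Barbier mode, in which the sulfonyl carbanion adds to the enal and Smiles rearrangement with loss of SO2 and tetrazolate should give the E C22=C23 alkene, the excess of the C2-symmetric bis-sulfone securing mono-olefination and the single alkenyl arm leaving the cyclobutene closed.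

Step 30
Reactants: 38 dienylcyclobutene sulfone
Product: 39 sulfone aldehyde
Conditions: (COCl)2, DMSO, CH2Cl2, −78 to −30 °C; Et3N, −78 to 0 °C
Reagents that add atoms: none
Why: Swern oxidation with excess activated DMSO cleaves and oxidises a primary triethylsilyl ether directly to the aldehyde (oxidative desilylation), the hindered secondary triethylsilyl ethers reacting much more slowly at −30 °C.

Step 31
Reactants: 39 sulfone aldehyde
Product: 40 26-membered trans-cyclobutene lactone
Conditions: KN(SiMe3)2 (slow addition), THF (1 mM), −78 to −30 °C; pH 7 buffer at −30 °C; work-up at or below 0 °C, stored at −20 °C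
Reagents that add atoms: none
Why: Intramolecular Julia–Kocienski olefination under high dilution closes the 26-membered ring by forming the E C16=C17 alkene (E preference of 1-phenyltetrazolyl sulfones with α-alkoxy aldehydes and a potassium counter-ion), and the cold quench keeps the trans-3,4-dialkenylcyclobutene formed here from opening.

Step 32
Reactants: 40 26-membered trans-cyclobutene lactone
Product: 41 hexakis(triethylsilyl) pentaene macrolide
Conditions: toluene (degassed), BHT (cat.), dark, 40 °C
Reagents that add atoms: none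
Why: Proposed new method: warming should break the C18–C21 σ-bond of the cyclobutene in a thermally allowed conrotatory 4π electrocyclic opening that makes C18=C19 and C20=C21 and joins the C16=C17 alkene and the C22–C25 diene into the all-E C16–C25 pentaene. The closest known reaction type is the thermal opening of trans-3,4-disubstituted cyclobutenes to E,E-dienes, which conjugating substituents on the breaking bond accelerate; it has not been used to expand a macrolactone and unveil a pentaene in one event. No ring is closed by bond formation: the 28-membered lactone arises from the 26-membered one by a pericyclic two-atom ring expansion driven by release of cyclobutene strain and gain of conjugation. No stereocentre is created and the two cyclobutene stereocentres are destroyed, so both diastereomers of 40 should give the same product. The selectivity needed is torquoselectivity: in the trans isomer the conrotatory mode that turns both alkenyl arms outward gives E,E, the alternative would turn both inward against a strong steric and electronic penalty, and the large flexible ring should not hinder either rotation. The low temperature keeps the step well below a stepwise Cope rearrangement of the divinylcyclobutene unit and below electrocyclisations of the polyene.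

Step 33
Reactants: 41 hexakis(triethylsilyl) pentaene macrolide
Product: 42 CNP0245606.1
Conditions: HF·pyridine, pyridine, THF, 0 °C, dark
Reagents that add atoms: none
Why: Fluoride-mediated desilylation with pyridine-buffered HF·pyridine removes the six triethylsilyl ethers under nearly neutral conditions that the pentaene, the allylic C15 carbinol and the lactone should tolerate.

**Compound list**

1 | (S)-4-benzyl-3-propanoyl-1,3-oxazolidin-2-one | CCC(=O)N1[C@@H](Cc2ccccc2)COC1=O | starting material
2 | 2-[(tert-butyldimethylsilyl)oxy]acetaldehyde | O=CCO[Si](C)(C)C(C)(C)C | starting material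
3 | (S)-4-benzyl-3-[(2S,3S)-4-[(tert-butyldimethylsilyl)oxy]-3-hydroxy-2-methylbutanoyl]-1,3-oxazolidin-2-one | O=C([C@@H](C)[C@H](O)CO[Si](C)(C)C(C)(C)C)N1[C@@H](Cc2ccccc2)COC1=O | intermediate
4 | (2S,3S)-4-[(tert-butyldimethylsilyl)oxy]-3-hydroxy-N-methoxy-N,2-dimethylbutanamide | CON(C)C(=O)[C@@H](C)[C@H](O)CO[Si](C)(C)C(C)(C)C | intermediate
5 | (2-methylprop-2-en-1-yl)magnesium chloride | C=C(C)C[Mg]Cl | starting material
6 | (5S,6S)-7-[(tert-butyldimethylsilyl)oxy]-6-hydroxy-2,5-dimethylhept-1-en-4-one | C=C(C)CC(=O)[C@@H](C)[C@H](O)CO[Si](C)(C)C(C)(C)C | intermediate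
7 | (2S,3R,4R)-1-[(tert-butyldimethylsilyl)oxy]-3,6-dimethylhept-6-ene-2,4-diol | C=C(C)C[C@@H](O)[C@@H](C)[C@H](O)CO[Si](C)(C)C(C)(C)C | intermediate
8 | tert-butyldimethyl{[(4S,5R,6R)-2,2,5-trimethyl-6-(2-methylprop-2-en-1-yl)-1,3-dioxan-4-yl]methoxy}silane | C=C(C)C[C@H]1OC(C)(C)O[C@H](CO[Si](C)(C)C(C)(C)C)[C@@H]1C | intermediate
9 | 1-[(4R,5R,6S)-6-{[(tert-butyldimethylsilyl)oxy]methyl}-2,2,5-trimethyl-1,3-dioxan-4-yl]propan-2-one (C10–C16 methyl ketone) | CC(=O)C[C@H]1OC(C)(C)O[C@H](CO[Si](C)(C)C(C)(C)C)[C@@H]1C | intermediate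
10 | (R)-2-[2-(benzyloxy)ethyl]oxirane | c1ccccc1COCC[C@@H]1CO1 | starting material
11 | but-3-en-1-ylmagnesium bromide | C=CCC[Mg]Br | starting material
12 | (S)-1-(benzyloxy)oct-7-en-3-ol | c1ccccc1COCC[C@@H](O)CCCC=C | intermediate
13 | {[(S)-1-(benzyloxy)oct-7-en-3-yl]oxy}triethylsilane | c1ccccc1COCC[C@@H](O[Si](CC)(CC)CC)CCCC=C | intermediate
14 | (S)-7-(benzyloxy)-5-[(triethylsilyl)oxy]heptanal (C3–C9 aldehyde) | c1ccccc1COCC[C@@H](O[Si](CC)(CC)CC)CCCC=O | intermediate
15 | (4S,8S)-10-(benzyloxy)-1-[(4R,5R,6S)-6-{[(tert-butyldimethylsilyl)oxy]methyl}-2,2,5-trimethyl-1,3-dioxan-4-yl]-4-hydroxy-8-[(triethylsilyl)oxy]decan-2-one | c1ccccc1COCC[C@@H](O[Si](CC)(CC)CC)CCC[C@H](O)CC(=O)C[C@H]1OC(C)(C)O[C@H](CO[Si](C)(C)C(C)(C)C)[C@@H]1C | intermediate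
16 | (2S,4S,8S)-10-(benzyloxy)-1-[(4R,5R,6S)-6-{[(tert-butyldimethylsilyl)oxy]methyl}-2,2,5-trimethyl-1,3-dioxan-4-yl]-8-[(triethylsilyl)oxy]decane-2,4-diol | c1ccccc1COCC[C@@H](O[Si](CC)(CC)CC)CCC[C@H](O)C[C@H](O)C[C@H]1OC(C)(C)O[C@H](CO[Si](C)(C)C(C)(C)C)[C@@H]1C | intermediate
17 | (2S,3R,4R,6S,8S,12S)-14-(benzyloxy)-3-methyltetradecane-1,2,4,6,8,12-hexol (C16 to C3) | c1ccccc1COCC[C@@H](O)CCC[C@H](O)C[C@H](O)C[C@@H](O)[C@@H](C)[C@H](O)CO | intermediate
18 | hexakis-O-triethylsilyl ether of 17 (silyl on O5, O9, O11, O13, O15, O16; C3 benzyl ether; configuration as in 17) | c1ccccc1COCC[C@@H](O[Si](CC)(CC)CC)CCC[C@H](O[Si](CC)(CC)CC)C[C@H](O[Si](CC)(CC)CC)C[C@@H](O[Si](CC)(CC)CC)[C@@H](C)[C@H](O[Si](CC)(CC)CC)CO[Si](CC)(CC)CC | intermediate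
19 | C3–C16 primary alcohol: 18 without the benzyl group (C3-OH free) | OCC[C@@H](O[Si](CC)(CC)CC)CCC[C@H](O[Si](CC)(CC)CC)C[C@H](O[Si](CC)(CC)CC)C[C@@H](O[Si](CC)(CC)CC)[C@@H](C)[C@H](O[Si](CC)(CC)CC)CO[Si](CC)(CC)CC | intermediate
20 | C3–C16 aldehyde (C3 = CHO; six triethylsilyl ethers on O5, O9, O11, O13, O15, O16) | O=CC[C@@H](O[Si](CC)(CC)CC)CCC[C@H](O[Si](CC)(CC)CC)C[C@H](O[Si](CC)(CC)CC)C[C@@H](O[Si](CC)(CC)CC)[C@@H](C)[C@H](O[Si](CC)(CC)CC)CO[Si](CC)(CC)CC | intermediate
21 | C1–C16 syn aldol imide: N-acyl (S)-4-benzyloxazolidin-2-one with C2 methyl, free C3-OH, six triethylsilyl ethers (C2, C3 and all later centres configured as in the target) | O=C([C@@H](C)[C@H](O)C[C@@H](O[Si](CC)(CC)CC)CCC[C@H](O[Si](CC)(CC)CC)C[C@H](O[Si](CC)(CC)CC)C[C@@H](O[Si](CC)(CC)CC)[C@@H](C)[C@H](O[Si](CC)(CC)CC)CO[Si](CC)(CC)CC)N1[C@@H](Cc2ccccc2)COC1=O | intermediate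
22 | heptakis(triethylsilyl) imide: 21 with C3-O-triethylsilyl | O=C([C@@H](C)[C@H](O[Si](CC)(CC)CC)C[C@@H](O[Si](CC)(CC)CC)CCC[C@H](O[Si](CC)(CC)CC)C[C@H](O[Si](CC)(CC)CC)C[C@@H](O[Si](CC)(CC)CC)[C@@H](C)[C@H](O[Si](CC)(CC)CC)CO[Si](CC)(CC)CC)N1[C@@H](Cc2ccccc2)COC1=O | intermediate
23 | C1–C16 acid: 2,14-dimethyl-3,5,9,11,13,15,16-heptakis[(triethylsilyl)oxy]hexadecanoic acid, stereocentres as in the target | OC(=O)[C@@H](C)[C@H](O[Si](CC)(CC)CC)C[C@@H](O[Si](CC)(CC)CC)CCC[C@H](O[Si](CC)(CC)CC)C[C@H](O[Si](CC)(CC)CC)C[C@@H](O[Si](CC)(CC)CC)[C@@H](C)[C@H](O[Si](CC)(CC)CC)CO[Si](CC)(CC)CC | intermediate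
24 | (2R,3R)-butane-2,3-diol | C[C@@H](O)[C@@H](C)O | starting material
25 | (2R,3S)-3-bromobutan-2-yl acetate | C[C@@H](OC(C)=O)[C@H](C)Br | intermediate
26 | (2R,3R)-2,3-dimethyloxirane | C[C@H]1O[C@@H]1C | intermediate
27 | vinylmagnesium bromide | C=C[Mg]Br | starting material
28 | (2R,3R)-3-methylpent-4-en-2-ol | C=C[C@@H](C)[C@@H](C)O | intermediate
29 | (E)-but-2-enal | C/C=C/C=O | starting material
30 | (2E,4R,5R)-5-hydroxy-4-methylhex-2-enal (C23–C28) | O=C/C=C/[C@@H](C)[C@@H](C)O | intermediate
31 | cis-cyclobut-3-ene-1,2-dicarboxylic anhydride (meso) | O=C1OC(=O)[C@H]2C=C[C@@H]12 | starting material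
32 | dimethyl cis-cyclobut-3-ene-1,2-dicarboxylate (meso) | COC(=O)[C@H]1C=C[C@H]1C(=O)OC | intermediate
33 | dimethyl trans-cyclobut-3-ene-1,2-dicarboxylate (racemic; 1R,2R drawn) | COC(=O)[C@@H]1C=C[C@H]1C(=O)OC | intermediate
34 | trans-cyclobut-3-ene-1,2-diyldimethanol (racemic) | OC[C@@H]1C=C[C@H]1CO | intermediate
35 | trans-3,4-bis{[(1-phenyl-1H-tetrazol-5-yl)sulfanyl]methyl}cyclobut-1-ene (racemic) | c1ccc(cc1)-n1nnnc1SC[C@@H]1C=C[C@H]1CSc1nnnn1-c1ccccc1 | intermediate
36 | trans-3,4-bis{[(1-phenyl-1H-tetrazol-5-yl)sulfonyl]methyl}cyclobut-1-ene (racemic) | O=S(=O)(C[C@@H]1C=C[C@H]1CS(=O)(=O)c1nnnn1-c1ccccc1)c1nnnn1-c1ccccc1 | intermediate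
37 | (2R,3R,4E)-3-methyl-6-oxohex-4-en-2-yl ester of acid 23 (ester-enal; C16 primary triethylsilyl ether) | O=C/C=C/[C@@H](C)[C@@H](C)OC(=O)[C@@H](C)[C@H](O[Si](CC)(CC)CC)C[C@@H](O[Si](CC)(CC)CC)CCC[C@H](O[Si](CC)(CC)CC)C[C@H](O[Si](CC)(CC)CC)C[C@@H](O[Si](CC)(CC)CC)[C@@H](C)[C@H](O[Si](CC)(CC)CC)CO[Si](CC)(CC)CC | intermediate
38 | ester of acid 23 with the C27 hydroxyl of a (22E,24E)-diene whose C22 carries a trans-4-{[(1-phenyl-1H-tetrazol-5-yl)sulfonyl]methyl}cyclobut-2-en-1-yl group (C18–C21 ring; one of two C18/C21 diastereomers drawn) | O=S(=O)(C[C@@H]1C=C[C@H]1/C=C/C=C/[C@@H](C)[C@@H](C)OC(=O)[C@@H](C)[C@H](O[Si](CC)(CC)CC)C[C@@H](O[Si](CC)(CC)CC)CCC[C@H](O[Si](CC)(CC)CC)C[C@H](O[Si](CC)(CC)CC)C[C@@H](O[Si](CC)(CC)CC)[C@@H](C)[C@H](O[Si](CC)(CC)CC)CO[Si](CC)(CC)CC)c1nnnn1-c1ccccc1 | intermediate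
39 | sulfone aldehyde: 38 with C16 as CHO (six secondary triethylsilyl ethers; one of two C18/C21 diastereomers drawn) | O=S(=O)(C[C@@H]1C=C[C@H]1/C=C/C=C/[C@@H](C)[C@@H](C)OC(=O)[C@@H](C)[C@H](O[Si](CC)(CC)CC)C[C@@H](O[Si](CC)(CC)CC)CCC[C@H](O[Si](CC)(CC)CC)C[C@H](O[Si](CC)(CC)CC)C[C@@H](O[Si](CC)(CC)CC)[C@@H](C)[C@H](O[Si](CC)(CC)CC)C=O)c1nnnn1-c1ccccc1 | intermediate
40 | 26-membered lactone with a trans-cyclobutene spanning C18–C21 (C19=C20 in the ring), E alkenes at C16=C17, C22=C23 and C24=C25, six triethylsilyl ethers (one of two C18/C21 diastereomers drawn) | C[C@H]1[C@H](O[Si](CC)(CC)CC)/C=C/[C@@H]2C=C[C@H]2/C=C/C=C/[C@@H](C)[C@@H](C)OC(=O)[C@@H](C)[C@H](O[Si](CC)(CC)CC)C[C@@H](O[Si](CC)(CC)CC)CCC[C@H](O[Si](CC)(CC)CC)C[C@H](O[Si](CC)(CC)CC)C[C@H]1O[Si](CC)(CC)CC | intermediate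
41 | hexakis(triethylsilyl) ether of the target (28-membered all-E pentaene lactone) | C[C@H]1[C@H](O[Si](CC)(CC)CC)/C=C/C=C/C=C/C=C/C=C/[C@@H](C)[C@@H](C)OC(=O)[C@@H](C)[C@H](O[Si](CC)(CC)CC)C[C@@H](O[Si](CC)(CC)CC)CCC[C@H](O[Si](CC)(CC)CC)C[C@H](O[Si](CC)(CC)CC)C[C@H]1O[Si](CC)(CC)CC | intermediate
42 | CNP0245606.1 (2S,3R,5S,9S,11S,13R,14R,15R,26R,27R; 16E,18E,20E,22E,24E) | C[C@H]1[C@H](O)/C=C/C=C/C=C/C=C/C=C/[C@@H](C)[C@@H](C)OC(=O)[C@@H](C)[C@H](O)C[C@@H](O)CCC[C@H](O)C[C@H](O)C[C@H]1O | target

**Totals and risks**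

Total step count: 33. Longest linear sequence: 21 steps (steps 1–6, 10–18, 28–33).

Steps most likely to fail:

1. Step 32 (ring expansion). What may go wrong: inward rotation of one alkenyl arm under transannular constraint, eroding E geometry at C18=C19 or C20=C21, or degradation of the cyclobutene or of the nascent pentaene before clean conversion. Fallback with known chemistry, setting out from 37 and returning at 41: the pentaene is assembled by cross-coupling without a cyclobutene. Takai iodo-olefination of the enal (CrCl2, CHI3, THF, 0 °C) gives the (22E,24E)-dienyl iodide ester F1. Swern oxidative desilylation as in step 30 gives the C16 aldehyde F2. A second Takai olefination gives the bis(alkenyl iodide) F3. Double Stille coupling with (1E,3E)-1,4-bis(tributylstannyl)buta-1,3-diene (Pd2(dba)3, AsPh3, iPr2NEt, DMF/THF, 1 mM, rt, dark) then inserts C18–C21 and closes the 28-membered ring to 41.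

2. Step 31 (macrocyclic olefination). What may go wrong: intermolecular olefination outrunning ring closure, enolisation and epimerisation at C15 of the α-silyloxy aldehyde by the amide base, or erosion of E selectivity. Fallback setting out from 22 (with 30 and 36) and returning at 40: the C16=C17 alkene is made intermolecularly and the 26-membered ring is closed at the ester.
   - Swern oxidative desilylation of 22 gives the imide aldehyde F4.
   - Julia–Kocienski reaction of 30 with excess 36 (KN(SiMe3)2, 2.2 equiv, THF, −78 °C) gives the dienylcyclobutene sulfone alcohol F5.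
   - The dianion of F5 (KN(SiMe3)2, −78 °C) is condensed with F4 to give the bis-alkenylcyclobutene imide F6.
   - LiOH/H2O2 at 0 °C gives the seco acid F7.
   - Shiina macrolactonisation (MNBA, DMAP, CH2Cl2, 1 mM, 0 °C) gives 40.
   - Everything from F6 onward is handled at or below 0 °C; any material that has already opened to the pentaene seco acid would lactonise to 41 directly.

3. Step 30 (oxidative desilylation). What may go wrong: loss of the less hindered secondary triethylsilyl ethers (C5, C9, C11) or incomplete conversion of the primary one under activated-DMSO conditions. Fallback setting out from 38 and returning at 39: the primary silyl ether is first removed by selective solvolysis (PPTS, MeOH/CH2Cl2, −10 °C) to give the C16 primary alcohol F8, which is oxidised under neutral conditions (Dess–Martin periodinane, pyridine, CH2Cl2, 0 °C) to 39.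

Further compounds
F1 | step 32 | (2R,3R,4E,6E)-7-iodo-3-methylhepta-4,6-dien-2-yl ester of acid 23 | I/C=C/C=C/[C@@H](C)[C@@H](C)OC(=O)[C@@H](C)[C@H](O[Si](CC)(CC)CC)C[C@@H](O[Si](CC)(CC)CC)CCC[C@H](O[Si](CC)(CC)CC)C[C@H](O[Si](CC)(CC)CC)C[C@@H](O[Si](CC)(CC)CC)[C@@H](C)[C@H](O[Si](CC)(CC)CC)CO[Si](CC)(CC)CC
F2 | step 32 | F1 with C16 as CHO (six secondary triethylsilyl ethers) | I/C=C/C=C/[C@@H](C)[C@@H](C)OC(=O)[C@@H](C)[C@H](O[Si](CC)(CC)CC)C[C@@H](O[Si](CC)(CC)CC)CCC[C@H](O[Si](CC)(CC)CC)C[C@H](O[Si](CC)(CC)CC)C[C@@H](O[Si](CC)(CC)CC)[C@@H](C)[C@H](O[Si](CC)(CC)CC)C=O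
F3 | step 32 | bis(alkenyl iodide): F2 with C16 converted to (E)-CH=CH–I (C16=C17) | I/C=C/C=C/[C@@H](C)[C@@H](C)OC(=O)[C@@H](C)[C@H](O[Si](CC)(CC)CC)C[C@@H](O[Si](CC)(CC)CC)CCC[C@H](O[Si](CC)(CC)CC)C[C@H](O[Si](CC)(CC)CC)C[C@@H](O[Si](CC)(CC)CC)[C@@H](C)[C@H](O[Si](CC)(CC)CC)/C=C/I
F4 | step 31 | imide aldehyde: 22 with C16 as CHO (six secondary triethylsilyl ethers) | O=C([C@@H](C)[C@H](O[Si](CC)(CC)CC)C[C@@H](O[Si](CC)(CC)CC)CCC[C@H](O[Si](CC)(CC)CC)C[C@H](O[Si](CC)(CC)CC)C[C@@H](O[Si](CC)(CC)CC)[C@@H](C)[C@H](O[Si](CC)(CC)CC)C=O)N1[C@@H](Cc2ccccc2)COC1=O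
F5 | step 31 | (2R,3R,4E,6E)-3-methyl-7-[trans-4-{[(1-phenyl-1H-tetrazol-5-yl)sulfonyl]methyl}cyclobut-2-en-1-yl]hepta-4,6-dien-2-ol (one of two ring diastereomers drawn) | O=S(=O)(C[C@@H]1C=C[C@H]1/C=C/C=C/[C@@H](C)[C@@H](C)O)c1nnnn1-c1ccccc1
F6 | step 31 | bis-alkenylcyclobutene imide: C1 N-acyl oxazolidinone, C16=C17 (E) joined to the cyclobutene, free C27-OH (one of two ring diastereomers drawn) | O=C([C@@H](C)[C@H](O[Si](CC)(CC)CC)C[C@@H](O[Si](CC)(CC)CC)CCC[C@H](O[Si](CC)(CC)CC)C[C@H](O[Si](CC)(CC)CC)C[C@@H](O[Si](CC)(CC)CC)[C@@H](C)[C@H](O[Si](CC)(CC)CC)/C=C/[C@@H]1C=C[C@H]1/C=C/C=C/[C@@H](C)[C@@H](C)O)N1[C@@H](Cc2ccccc2)COC1=O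
F7 | step 31 | seco acid: F6 with C1 as CO2H | OC(=O)[C@@H](C)[C@H](O[Si](CC)(CC)CC)C[C@@H](O[Si](CC)(CC)CC)CCC[C@H](O[Si](CC)(CC)CC)C[C@H](O[Si](CC)(CC)CC)C[C@@H](O[Si](CC)(CC)CC)[C@@H](C)[C@H](O[Si](CC)(CC)CC)/C=C/[C@@H]1C=C[C@H]1/C=C/C=C/[C@@H](C)[C@@H](C)O
F8 | step 30 | C16 primary alcohol: 38 with C16-OH free | O=S(=O)(C[C@@H]1C=C[C@H]1/C=C/C=C/[C@@H](C)[C@@H](C)OC(=O)[C@@H](C)[C@H](O[Si](CC)(CC)CC)C[C@@H](O[Si](CC)(CC)CC)CCC[C@H](O[Si](CC)(CC)CC)C[C@H](O[Si](CC)(CC)CC)C[C@@H](O[Si](CC)(CC)CC)[C@@H](C)[C@H](O[Si](CC)(CC)CC)CO)c1nnnn1-c1ccccc1
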